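**Retrosynthetic overview**
1. Target 28 ⇐ desilylation, reagent-controlled epoxidation of the 1(10)-Z olefin, C3 reduction/acetylation and C8 angeloylation ⇐ ten-membered hydroxy enone 21 (from β-keto sulfone 20 with SmI2).
2. Key step: 20 ⇐ anionic ring expansion of the seven-membered enoate lactone 18. The C2 sulfonyl carbanion attacks the lactone carbonyl C3 and the ring oxygen leaves as the C8 alkoxide (seven-membered lactone → ten-membered carbocycle).
3. 18 ⇐ ring-closing metathesis (C4=C5, Z fixed by the seven-membered ring) of ester 17 ⇐ Mitsunobu esterification with inversion at C8 of Barbier adduct 13.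
4. 13 ⇐ indium Barbier coupling (C7–C8) of bromobutenolide 12 (C6 from a Sharpless kinetic resolution) with Z-sulfonyl aldehyde 5 (Z-C1=C10 taken from six-membered lactone 1).
5. Ring order: butenolide → α-methylene-γ-lactone → seven-membered lactone → ten-membered carbocycle → epoxide.

Assumption: germacrane numbering (ring C1–C10, lactone carbons C11–C13, C14 on C10, C15 on C4) is used for all intermediates, and D-(−)-diisopropyl tartrate is taken to leave the (S)-dienol 9 unreacted in the kinetic resolution.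

**Step 1**
Reactants: 1 4-methyl-5,6-dihydro-2H-pyran-2-one
Product: 2 (2Z)-3-methylpent-2-ene-1,5-diol
Conditions: iBu2AlH (3.5 equiv), CH2Cl2, −78 → 0 °C; Rochelle salt
Reagents that add atoms: none
Why: DIBAL-H 1,2-reduction of the unsaturated lactone to the diol keeps the olefin geometry that was locked in the six-membered ring, which becomes the Z-C1=C10 bond.

**Step 2**
Reactants: 2 (2Z)-3-methylpent-2-ene-1,5-diol
Product: 4 (3Z)-3-methyl-5-(phenylsulfonyl)pent-3-en-1-ol, via allylic chloride 3 (not isolated)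
Conditions: NCS, Me2S, CH2Cl2, −20 → 0 °C; then PhSO2Na, Bu4NI (cat.), DMF, 25 °C
Reagents that add atoms: sodium benzenesulfinate [Na+].[O-]S(=O)c1ccccc1
Why: Corey–Kim chlorination converts only the allylic hydroxyl without transposition, and SN2 S-alkylation of the sulfinate gives the allyl sulfone with the Z-olefin untouched.

**Step 3**
Reactants: 4 (3Z)-3-methyl-5-(phenylsulfonyl)pent-3-en-1-ol
Product: 5 (3Z)-3-methyl-5-(phenylsulfonyl)pent-3-enal
Conditions: DMP, NaHCO3, CH2Cl2, 0 °C (used crude)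
Reagents that add atoms: none
Why: Buffered Dess–Martin oxidation gives the β,γ-unsaturated aldehyde under neutral conditions, so the olefin neither moves into conjugation nor isomerises.

**Step 4**
Reactants: 6 (2E)-but-2-enal; 7 ethenylmagnesium bromide CH2=CHMgBr
Product: 8 rac-(4E)-hexa-1,4-dien-3-ol
Conditions: THF, −78 °C; aq. NH4Cl
Reagents that add atoms: none
Why: Grignard 1,2-addition to the enal gives the racemic bis-allylic alcohol whose two alkenyl groups differ enough for the next two steps.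

**Step 5**
Reactants: 8 rac-(4E)-hexa-1,4-dien-3-ol
Product: 9 (3S,4E)-hexa-1,4-dien-3-ol
Conditions: Ti(OiPr)4, D-(−)-DIPT, tBuOOH (0.6 equiv), 4 Å MS, CH2Cl2, −20 °C
Reagents that add atoms: none
Why: Sharpless kinetic resolution epoxidises the E-propenyl unit of the (R)-alcohol much faster, so the (S)-alcohol that carries the future C6 centre is recovered in high ee.

**Step 6**
Reactants: 9 (3S,4E)-hexa-1,4-dien-3-ol; 10 2-(bromomethyl)prop-2-enoic acid
Product: 11 (3S,4E)-hexa-1,4-dien-3-yl 2-(bromomethyl)prop-2-enoate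
Conditions: DCC, DMAP (5 mol %), CH2Cl2, 0 °C
Reagents that add atoms: none
Why: Steglich esterification acylates the carbinol oxygen without touching the stereocentre.

**Step 7**
Reactants: 11 (3S,4E)-hexa-1,4-dien-3-yl 2-(bromomethyl)prop-2-enoate
Product: 12 (5R)-3-(bromomethyl)-5-[(1E)-prop-1-en-1-yl]furan-2(5H)-one
Conditions: second-generation Grubbs catalyst RuCl2(H2IMes)(PCy3)(=CHPh) (5 mol %), CH2Cl2, 40 °C
Reagents that add atoms: none
Why: Ring-closing metathesis starts at the terminal vinyl group and closes onto the acrylate to give the butenolide, leaving the slower E-propenyl group on C6 (configuration unchanged).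

**Step 8**
Reactants: 12 (5R)-3-(bromomethyl)-5-[(1E)-prop-1-en-1-yl]furan-2(5H)-one; 5 (3Z)-3-methyl-5-(phenylsulfonyl)pent-3-enal
Product: 13 (4R,5R)-4-[(1S,3Z)-1-hydroxy-3-methyl-5-(phenylsulfonyl)pent-3-en-1-yl]-3-methylidene-5-[(1E)-prop-1-en-1-yl]oxolan-2-one
Conditions: In, THF–H2O (1:1), 25 °C
Reagents that add atoms: none
Why: In the indium Barbier allylation the allylindium attacks through its γ-carbon (C7) on the face anti to the C6 propenyl group (trans lactone) via a closed Zimmerman–Traxler chair, which gives the anti adduct at C8 (8S, the epimer needed for the next step) and unveils the α-methylene lactone.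

**Step 9**
Reactants: 14 methyl 2-(hydroxymethyl)prop-2-enoate
Product: 16 2-{[(tert-butyldimethylsilyl)oxy]methyl}prop-2-enoic acid, via silyl ether methyl ester 15 (not isolated)
Conditions: TBSCl, imidazole, DMF, 25 °C; then LiOH, THF–H2O, 0 °C; HCl to pH 4
Reagents that add atoms: tert-butyldimethylsilyl chloride CC(C)(C)[Si](C)(C)Cl; lithium hydroxide [Li+].[OH-]
Why: Silylation followed by saponification gives the protected C3–C4–C15 acid for the Mitsunobu coupling.

**Step 10**
Reactants: 13 (Barbier adduct, 8S); 16 2-{[(tert-butyldimethylsilyl)oxy]methyl}prop-2-enoic acid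
Product: 17 (1R,3Z)-3-methyl-1-{(2R,3R)-4-methylidene-5-oxo-2-[(1E)-prop-1-en-1-yl]oxolan-3-yl}-5-(phenylsulfonyl)pent-3-en-1-yl 2-{[(tert-butyldimethylsilyl)oxy]methyl}prop-2-enoate
Conditions: PPh3, DIAD, toluene, 0 → 25 °C
Reagents that add atoms: none
Why: Mitsunobu esterification displaces the activated C8 oxygen with the carboxylate under clean inversion, which sets the required 8R (8β-oxygen) configuration and attaches C3.

**Step 11**
Reactants: 17 (ester, 8R)
Product: 18 (6R,7R,8R)-15-(tert-butyldimethylsilyloxy)-2-(phenylsulfonyl)-2,3-secogermacra-1(10)Z,4Z,11(13)-triene-3,8:12,6-diolide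
Conditions: second-generation Hoveyda–Grubbs catalyst RuCl2(H2IMes)(=CH-C6H4-2-OiPr) (10 mol %), toluene (2 mM), 80 °C
Reagents that add atoms: none
Why: Ring-closing metathesis between the propenyl group and the 2-substituted acrylate closes the seven-membered enoate lactone with loss of propene, and the small ring allows only the cis C4=C5 bond (C3 and C6 cis, C15 outside).

**Step 12**
Reactants: 18 (seven-membered bis-lactone)
Product: 20 (6R,7R,8R)-15-(tert-butyldimethylsilyloxy)-8-hydroxy-3-oxo-2-(phenylsulfonyl)germacra-1(10)Z,4Z,11(13)-trien-12,6-olide (C2 epimers), via bridged tetrahedral alkoxide 19 (not isolated)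
Conditions: LiN(SiMe3)2 (1.05 equiv), THF (5 mM), −78 → 0 °C; aq. NH4Cl
Reagents that add atoms: none
Why: Proposed new method: the allylic sulfone is the most acidic C–H (pKa about 22), so its Z-configured α-sulfonyl carbanion, held four atoms from C8, adds through a seven-membered transition state to the lactone carbonyl C3, and the bridged tetrahedral alkoxide 19 collapses by expelling the ring oxygen as the C8 alkoxide, which is at once protonated by the new β-keto sulfone (pKa about 12), so the stabilised enolate of 20 is the thermodynamic sink and the C2–C3 bond of the ten-membered carbocycle is formed with both Z-olefins and C6–C8 untouched; the closest known reaction types are the acylation of α-sulfonyl carbanions by lactones, the Dieckmann condensation and lactone-to-carbocycle ring expansions by intramolecular nucleophilic acyl substitution with SmI2, none shown for a sulfonyl carbanion turning a medium-ring lactone into a ten-membered carbocycle.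

**Step 13**
Reactants: 20 (β-keto sulfone)
Product: 21 (6R,7R,8R)-15-(tert-butyldimethylsilyloxy)-8-hydroxy-3-oxogermacra-1(10)Z,4Z,11(13)-trien-12,6-olide
Conditions: SmI2 (2.2 equiv), THF–MeOH, −78 °C
Reagents that add atoms: none
Why: Reductive desulfonylation of the α-sulfonyl ketone is far faster than reduction of the enone or the methylene lactone, and kinetic protonation of the samarium dienolate at C2 keeps the 1(10) olefin Z and out of conjugation.

**Step 14**
Reactants: 21 (hydroxy enone); 22 angelic acid [(2Z)-2-methylbut-2-enoic acid]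
Product: 24 (6R,7R,8R)-8-angeloyloxy-15-(tert-butyldimethylsilyloxy)-3-oxogermacra-1(10)Z,4Z,11(13)-trien-12,6-olide, via mixed anhydride 23 (not isolated)
Conditions: 2,4,6-Cl3C6H2COCl, Et3N, toluene, 25 °C; then 21, DMAP, 25 °C
Reagents that add atoms: none
Why: Yamaguchi esterification acylates the 8β-hydroxyl with retention and is the standard way to install an angelate without isomerisation to the tiglate.

**Step 15**
Reactants: 24 (enone angelate)
Product: 26 (3S,6R,7R,8R)-3-acetoxy-8-angeloyloxy-15-(tert-butyldimethylsilyloxy)germacra-1(10)Z,4Z,11(13)-trien-12,6-olide, via allylic alcohol 25 (not isolated)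
Conditions: (R)-Me-CBS (20 mol %), catecholborane, toluene, −78 °C; MeOH; then Ac2O, Et3N, DMAP, CH2Cl2, 0 °C
Reagents that add atoms: acetic anhydride CC(=O)OC(C)=O
Why: Corey–Bakshi–Shibata 1,2-reduction under reagent control (the alkenyl C4 acts as the large group, the (R)-catalyst gives the 3S alcohol) sets C3, and acetylation of the crude alcohol fixes it as the 3β-acetate.

**Step 16**
Reactants: 26 (trienolide)
Product: 27 (1R,3S,6R,7R,8R,10S)-3-acetoxy-8-angeloyloxy-15-(tert-butyldimethylsilyloxy)-1,10-epoxygermacra-4Z,11(13)-dien-12,6-olide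
Conditions: D-fructose-derived Shi ketone (30 mol %), KHSO5 (Oxone), K2CO3, Bu4NHSO4, MeCN–(MeO)2CH2–aq. buffer pH 10.5, 0 °C
Reagents that add atoms: potassium peroxymonosulfate [K+].[O-]S(=O)(=O)OO
Why: In the Shi epoxidation the electrophilic dioxirane selects the only electron-rich olefin (the 4,5-olefin carries three allylic oxygens, the methylene lactone and angelate are electron-poor), and the spiro transition state of the D-fructose ketone, as for 1-substituted cycloalkenes, delivers oxygen to the β-face to give the cis (1R,10S) epoxide.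

**Step 17**
Reactants: 27 (epoxide silyl ether)
Product: 28 (1R,3S,6R,7R,8R,10S)-3-acetoxy-8-angeloyloxy-1,10-epoxy-15-hydroxygermacra-4Z,11(13)-dien-12,6-olide (target)
Conditions: HF·pyridine, pyridine, THF, 0 °C
Reagents that add atoms: none
Why: Buffered fluoride desilylation frees the C15 hydroxyl under non-basic conditions, which avoids acetate migration from O3 to O15 and opening of the trisubstituted epoxide.

**Compound list**
1 | 4-methyl-5,6-dihydro-2H-pyran-2-one | CC1=CC(=O)OCC1 | starting material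
2 | (2Z)-3-methylpent-2-ene-1,5-diol | OC/C=C(/C)CCO | intermediate
3 | (3Z)-5-chloro-3-methylpent-3-en-1-ol | ClC/C=C(/C)CCO | intermediate
4 | (3Z)-3-methyl-5-(phenylsulfonyl)pent-3-en-1-ol | O=S(=O)(C/C=C(/C)CCO)c1ccccc1 | intermediate
5 | (3Z)-3-methyl-5-(phenylsulfonyl)pent-3-enal | O=S(=O)(C/C=C(/C)CC=O)c1ccccc1 | intermediate
6 | (2E)-but-2-enal | C/C=C/C=O | starting material
7 | ethenylmagnesium bromide | C=C[Mg]Br | starting material
8 | rac-(4E)-hexa-1,4-dien-3-ol | C=CC(O)/C=C/C | intermediate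
9 | (3S,4E)-hexa-1,4-dien-3-ol | O[C@@H](C=C)/C=C/C | intermediate
10 | 2-(bromomethyl)prop-2-enoic acid | C=C(CBr)C(=O)O | starting material
11 | (3S,4E)-hexa-1,4-dien-3-yl 2-(bromomethyl)prop-2-enoate | C=C(CBr)C(=O)O[C@@H](C=C)/C=C/C | intermediate
12 | (5R)-3-(bromomethyl)-5-[(1E)-prop-1-en-1-yl]furan-2(5H)-one | O=C1O[C@H](/C=C/C)C=C1CBr | intermediate
13 | (4R,5R)-4-[(1S,3Z)-1-hydroxy-3-methyl-5-(phenylsulfonyl)pent-3-en-1-yl]-3-methylidene-5-[(1E)-prop-1-en-1-yl]oxolan-2-one | C=C1C(=O)O[C@H](/C=C/C)[C@H]1[C@@H](O)C/C(C)=C\CS(=O)(=O)c1ccccc1 | intermediate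
14 | methyl 2-(hydroxymethyl)prop-2-enoate | C=C(CO)C(=O)OC | starting material
15 | methyl 2-{[(tert-butyldimethylsilyl)oxy]methyl}prop-2-enoate | C=C(CO[Si](C)(C)C(C)(C)C)C(=O)OC | intermediate
16 | 2-{[(tert-butyldimethylsilyl)oxy]methyl}prop-2-enoic acid | C=C(CO[Si](C)(C)C(C)(C)C)C(=O)O | intermediate
17 | (1R,3Z)-3-methyl-1-{(2R,3R)-4-methylidene-5-oxo-2-[(1E)-prop-1-en-1-yl]oxolan-3-yl}-5-(phenylsulfonyl)pent-3-en-1-yl 2-{[(tert-butyldimethylsilyl)oxy]methyl}prop-2-enoate | C=C1C(=O)O[C@H](/C=C/C)[C@H]1[C@H](OC(=O)C(=C)CO[Si](C)(C)C(C)(C)C)C/C(C)=C\CS(=O)(=O)c1ccccc1 | intermediate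
18 | (6R,7R,8R)-15-(tert-butyldimethylsilyloxy)-2-(phenylsulfonyl)-2,3-secogermacra-1(10)Z,4Z,11(13)-triene-3,8:12,6-diolide | C=C1C(=O)O[C@@H]2/C=C(/CO[Si](C)(C)C(C)(C)C)C(=O)O[C@H](C/C(C)=C\CS(=O)(=O)c3ccccc3)[C@@H]12 | intermediate
19 | bridged tetrahedral adduct, (6R,7R,8R)-3,8-epoxy-3-hydroxy-2-(phenylsulfonyl)-15-(tert-butyldimethylsilyloxy)germacra-1(10)Z,4Z,11(13)-trien-12,6-olide, present as its lithium alkoxide (transient C2 and C3 centres not assigned) | C=C1C(=O)O[C@@H]2/C=C(/CO[Si](C)(C)C(C)(C)C)C3(O)C(S(=O)(=O)c4ccccc4)/C=C(C)\C[C@@H](O3)[C@@H]12 | intermediate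
20 | (6R,7R,8R)-15-(tert-butyldimethylsilyloxy)-8-hydroxy-3-oxo-2-(phenylsulfonyl)germacra-1(10)Z,4Z,11(13)-trien-12,6-olide (C2 epimers) | C=C1C(=O)O[C@@H]2/C=C(/CO[Si](C)(C)C(C)(C)C)C(=O)C(S(=O)(=O)c3ccccc3)/C=C(C)\C[C@@H](O)[C@@H]12 | intermediate
21 | (6R,7R,8R)-15-(tert-butyldimethylsilyloxy)-8-hydroxy-3-oxogermacra-1(10)Z,4Z,11(13)-trien-12,6-olide | C=C1C(=O)O[C@@H]2/C=C(/CO[Si](C)(C)C(C)(C)C)C(=O)C/C=C(C)\C[C@@H](O)[C@@H]12 | intermediate
22 | angelic acid, (2Z)-2-methylbut-2-enoic acid | C/C=C(/C)C(=O)O | starting material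
23 | (2Z)-2-methylbut-2-enoic 2,4,6-trichlorobenzoic anhydride | C/C=C(/C)C(=O)OC(=O)c1c(Cl)cc(Cl)cc1Cl | intermediate
24 | (6R,7R,8R)-8-angeloyloxy-15-(tert-butyldimethylsilyloxy)-3-oxogermacra-1(10)Z,4Z,11(13)-trien-12,6-olide | C=C1C(=O)O[C@@H]2/C=C(/CO[Si](C)(C)C(C)(C)C)C(=O)C/C=C(C)\C[C@@H](OC(=O)/C(C)=C\C)[C@@H]12 | intermediate
25 | (3S,6R,7R,8R)-8-angeloyloxy-15-(tert-butyldimethylsilyloxy)-3-hydroxygermacra-1(10)Z,4Z,11(13)-trien-12,6-olide | C=C1C(=O)O[C@@H]2/C=C(/CO[Si](C)(C)C(C)(C)C)[C@@H](O)C/C=C(C)\C[C@@H](OC(=O)/C(C)=C\C)[C@@H]12 | intermediate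
26 | (3S,6R,7R,8R)-3-acetoxy-8-angeloyloxy-15-(tert-butyldimethylsilyloxy)germacra-1(10)Z,4Z,11(13)-trien-12,6-olide | C=C1C(=O)O[C@@H]2/C=C(/CO[Si](C)(C)C(C)(C)C)[C@@H](OC(C)=O)C/C=C(C)\C[C@@H](OC(=O)/C(C)=C\C)[C@@H]12 | intermediate
27 | (1R,3S,6R,7R,8R,10S)-3-acetoxy-8-angeloyloxy-15-(tert-butyldimethylsilyloxy)-1,10-epoxygermacra-4Z,11(13)-dien-12,6-olide | C=C1C(=O)O[C@@H]2/C=C(/CO[Si](C)(C)C(C)(C)C)[C@@H](OC(C)=O)C[C@H]3O[C@@]3(C)C[C@@H](OC(=O)/C(C)=C\C)[C@@H]12 | intermediate
28 | (1R,3S,6R,7R,8R,10S)-3-acetoxy-8-angeloyloxy-1,10-epoxy-15-hydroxygermacra-4Z,11(13)-dien-12,6-olide | C=C1C(=O)O[C@@H]2/C=C(/CO)[C@@H](OC(C)=O)C[C@H]3O[C@@]3(C)C[C@@H](OC(=O)/C(C)=C\C)[C@@H]12 | target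

**Step count and risks**
Total step count: 17 (steps 2, 9, 14 and 15 are two-stage one-flask operations).
Longest linear sequence: 13 steps (4, 5, 6, 7, 8, 10, 11, 12, 13, 14, 15, 16, 17).

Three steps most likely to fail:

Step 12 (the proposed ring expansion; the carbanion may fail to add, or the bridged adduct may not collapse). The fallback sets out from 17 and comes back at 20. Ester 17 is treated with LiN(SiMe3)2 in THF at −78 °C, so that the sulfonyl carbanion is acylated by the neighbouring open-chain ester (ordinary Claisen-type acylation of an α-sulfonyl carbanion, O→C acyl transfer). This gives the acyclic hydroxy β-keto sulfone (4R,5R)-4-[(1R,3Z)-7-{[(tert-butyldimethylsilyl)oxy]methyl}-1-hydroxy-3-methyl-6-oxo-5-(phenylsulfonyl)octa-3,7-dien-1-yl]-3-methylidene-5-[(1E)-prop-1-en-1-yl]oxolan-2-one F1. The ten-membered ring is then closed directly by ring-closing metathesis of the enone methylene with the propenyl group (second-generation Hoveyda–Grubbs catalyst, toluene, 1 mM, 80 °C), which gives 20. The ring is then made by macrocyclisation instead of ring expansion, and the Z geometry at C4=C5 is no longer enforced by a small ring.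

Step 10 (Mitsunobu inversion at the hindered C8 carbinol; elimination or no reaction). The fallback sets out from 13 and comes back at 17. Oxidation with DMP/NaHCO3 gives the ketone (4S,5R)-3-methylidene-4-[(3Z)-3-methyl-5-(phenylsulfonyl)pent-3-enoyl]-5-[(1E)-prop-1-en-1-yl]oxolan-2-one F2. Reagent-controlled reduction with (S)-Me-CBS and catecholborane gives the epimeric alcohol (4R,5R)-4-[(1R,3Z)-1-hydroxy-3-methyl-5-(phenylsulfonyl)pent-3-en-1-yl]-3-methylidene-5-[(1E)-prop-1-en-1-yl]oxolan-2-one F3. F3 is acylated with retention by acid 16 (DCC, DMAP, CH2Cl2) to give 17.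

Step 16 (facial and site selectivity of the epoxidation on the macrocycle; base-sensitive esters). The fallback sets out from 26 and comes back at 27. If the oxidant prefers the α-face, NBS in THF–H2O at 0 °C is used instead, so that the bromonium ion forms on that face and water opens it anti at C10. This gives the bromohydrin (1S,3S,6R,7R,8R,10S)-3-acetoxy-8-angeloyloxy-1-bromo-15-(tert-butyldimethylsilyloxy)-10-hydroxygermacra-4Z,11(13)-dien-12,6-olide F4. K2CO3 in acetone then closes it with inversion at C1 to the β-epoxide 27.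

**Further compounds**
F1 | step 12 | (4R,5R)-4-[(1R,3Z)-7-{[(tert-butyldimethylsilyl)oxy]methyl}-1-hydroxy-3-methyl-6-oxo-5-(phenylsulfonyl)octa-3,7-dien-1-yl]-3-methylidene-5-[(1E)-prop-1-en-1-yl]oxolan-2-one | C=C1C(=O)O[C@H](/C=C/C)[C@H]1[C@H](O)C/C(C)=C\C(C(=O)C(=C)CO[Si](C)(C)C(C)(C)C)S(=O)(=O)c1ccccc1
F2 | step 10 | (4S,5R)-3-methylidene-4-[(3Z)-3-methyl-5-(phenylsulfonyl)pent-3-enoyl]-5-[(1E)-prop-1-en-1-yl]oxolan-2-one | C=C1C(=O)O[C@H](/C=C/C)[C@H]1C(=O)C/C(C)=C\CS(=O)(=O)c1ccccc1
F3 | step 10 | (4R,5R)-4-[(1R,3Z)-1-hydroxy-3-methyl-5-(phenylsulfonyl)pent-3-en-1-yl]-3-methylidene-5-[(1E)-prop-1-en-1-yl]oxolan-2-one | C=C1C(=O)O[C@H](/C=C/C)[C@H]1[C@H](O)C/C(C)=C\CS(=O)(=O)c1ccccc1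
F4 | step 16 | (1S,3S,6R,7R,8R,10S)-3-acetoxy-8-angeloyloxy-1-bromo-15-(tert-butyldimethylsilyloxy)-10-hydroxygermacra-4Z,11(13)-dien-12,6-olide | C=C1C(=O)O[C@@H]2/C=C(/CO[Si](C)(C)C(C)(C)C)[C@@H](OC(C)=O)C[C@H](Br)[C@@](C)(O)C[C@@H](OC(=O)/C(C)=C\C)[C@@H]12
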